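**Retrosynthetic overview**
1. Last operations: removal of a methoxymethyl group and, before it, the biaryl bond between C5 of the dihydrobenzofuran and C2 of the benzofuran, made by steric-controlled C–H borylation of the core and Suzuki–Miyaura coupling with a 2-iodobenzofuran.
2. The C3 hydroxymethyl group comes from an (E)-propenyl group by ozonolysis and NaBH4 reduction.
3. Key disconnection: the dihydrofuran ring is opened at O1–C7a and then at C2–C3, leading back to an acyclic (Z)-allyl benzyl ether. Forward, one anionic cascade ([2,3]-Wittig rearrangement, then intramolecular SNAr at an ortho C–F) forms C2–C3, both stereocentres and the O1–C7a bond.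
4. Enabling feature: C2 carries the ring oxygen and the guaiacyl ring, C3 carries the aryl carbon C3a and a one-carbon branch, and C7a sits ortho to C3a next to the C7 methoxy group. The O-substituted C2–C3 bond is thus the product pattern of a [2,3]-Wittig shift, its alkoxide oxygen ends four atoms from C7a (5-exo), and C7a can start as the C–F carbon of a commercial 2-fluoroanisole.
5. Ring order: the benzofuran ring is built separately (Sonogashira coupling and heteroannulation from dihydroconiferyl alcohol), the dihydrofuran ring in the key step; all benzene rings are bought, and the absolute configuration comes from (R)-but-3-yn-2-ol.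

Key step: step 6

Assumption: the [2,3]-Wittig rearrangement is taken to follow its usual course for secondary (Z)-allyl benzyl ethers (Z-alkene gives the syn alkoxide, carbinol methyl group outside in the envelope transition state); the (R)-alkynol was chosen on that basis.

**Step 1**
Reactants: 1 vanillyl alcohol
Product: 2 [3-methoxy-4-(methoxymethoxy)phenyl]methanol
Conditions: MOMCl, K2CO3, acetone, 0 → 20 °C
Reagents that add atoms: chloromethyl methyl ether, COCCl
Why: K2CO3 deprotonates only the much more acidic phenol, so the Williamson-type O-alkylation should protect the phenol and leave the benzylic alcohol free.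

**Step 2**
Reactants: 2 [3-methoxy-4-(methoxymethoxy)phenyl]methanol
Product: 4 4-(chloromethyl)-2-methoxy-1-(methoxymethoxy)benzene, via benzylic mesylate 3 (not isolated)
Conditions: MsCl, Et3N, CH2Cl2, 0 → 20 °C; used crude
Reagents that add atoms: methanesulfonyl chloride, CS(=O)(=O)Cl (its chlorine ends in the product)
Why: Mesylation of the electron-rich benzylic alcohol followed by in situ SN2 displacement by the chloride of the triethylammonium salt should give the benzyl chloride under buffered conditions that spare the acetal.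

**Step 3**
Reactants: 5 1-bromo-2-fluoro-3-methoxybenzene; 6 (R)-but-3-yn-2-ol
Product: 7 (2R)-4-(2-fluoro-3-methoxyphenyl)but-3-yn-2-ol
Conditions: PdCl2(PPh3)2 (cat.), CuI (cat.), Et3N/THF, 60 °C
Reagents that add atoms: none
Why: Sonogashira coupling of the aryl bromide (activated by the ortho fluorine) with the terminal alkyne forms the aryl–alkyne bond without touching the carbinol stereocentre, which is bought as the (R)-alcohol.

**Step 4**
Reactants: 7 (2R)-4-(2-fluoro-3-methoxyphenyl)but-3-yn-2-ol; 4 4-(chloromethyl)-2-methoxy-1-(methoxymethoxy)benzene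
Product: 9 4-({[(2R)-4-(2-fluoro-3-methoxyphenyl)but-3-yn-2-yl]oxy}methyl)-2-methoxy-1-(methoxymethoxy)benzene, via sodium alkoxide 8 (not isolated)
Conditions: NaH, THF/DMF, 0 °C; then 4, Bu4NI (cat.), 0 → 20 °C
Reagents that add atoms: none
Why: Williamson ether synthesis in which the pre-formed sodium alkoxide displaces chloride from the reactive benzylic chloride; the C–O bond at the stereocentre is not broken, so the R configuration is kept.

**Step 5**
Reactants: 9 4-({[(2R)-4-(2-fluoro-3-methoxyphenyl)but-3-yn-2-yl]oxy}methyl)-2-methoxy-1-(methoxymethoxy)benzene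
Product: 10 4-({[(2R,3Z)-4-(2-fluoro-3-methoxyphenyl)but-3-en-2-yl]oxy}methyl)-2-methoxy-1-(methoxymethoxy)benzene
Conditions: H2 (1 atm), Pd/CaCO3 (Pb(OAc)2-poisoned), quinoline, EtOAc, 20 °C
Reagents that add atoms: none
Why: Lindlar semihydrogenation adds H2 syn on the poisoned Pd surface and should stop at the (Z)-alkene, which the key step needs for syn selectivity.

**Step 6**
Reactants: 10 4-({[(2R,3Z)-4-(2-fluoro-3-methoxyphenyl)but-3-en-2-yl]oxy}methyl)-2-methoxy-1-(methoxymethoxy)benzene
Product: 13 (2S,3S)-7-methoxy-2-[3-methoxy-4-(methoxymethoxy)phenyl]-3-[(1E)-prop-1-en-1-yl]-2,3-dihydro-1-benzofuran, via α-lithiated benzyl ether 11 (not isolated), via lithium syn-alkoxide 12 (not isolated)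
Conditions: n-BuLi (1.1 equiv), THF, −78 °C; then DMPU, −78 → 60 °C; aq. NH4Cl
Reagents that add atoms: none
Why: Proposed new method: n-BuLi removes a benzylic proton of the benzyl ether, the α-alkoxy benzyllithium 11 undergoes the suprafacial [2,3]-Wittig rearrangement through a five-membered envelope transition state, and the lithium alkoxide 12 released, once DMPU is added and the mixture warmed, attacks the C–F carbon by addition–elimination (SNAr through a Meisenheimer adduct); the closest known reaction types are the [2,3]-Wittig rearrangement of secondary (Z)-allyl benzyl ethers with 1,3-chirality transfer and the base-mediated cyclisation of 2-(2-fluoroaryl)ethanols to 2,3-dihydrobenzofurans, which have not been run as one anionic cascade. The dihydrofuran ring closes 5-exo-trig by attack of the alkoxide oxygen on the fluorinated arene carbon ortho to the side chain. C3 is set by chirality transfer from the (R)-carbinol carbon: allylic 1,3-strain against the cis aryl group keeps the methyl group outside, the new C–C bond forms on the face from which oxygen departs, and this also fixes the (E)-propenyl group. C2 is set relative to C3 by the exo position of the aryl group on the carbanion, which from a Z-alkene should give the syn alkoxide and hence the 2,3-trans ring. The step needs benzylic rather than allylic lithiation (the allylic C–H is held in the alkene plane by the same 1,3-strain and is not acidified), [2,3] over [1,2] shift (favoured at −78 °C) and no epimerisation at the benzylic-allylic C3–H, which is secured because the alkoxide is the only base present and is consumed as LiF forms.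

**Step 7**
Reactants: 13 (2S,3S)-7-methoxy-2-[3-methoxy-4-(methoxymethoxy)phenyl]-3-[(1E)-prop-1-en-1-yl]-2,3-dihydro-1-benzofuran
Product: 15 [(2S,3R)-7-methoxy-2-[3-methoxy-4-(methoxymethoxy)phenyl]-2,3-dihydro-1-benzofuran-3-yl]methanol, via 3-carbaldehyde 14 (not isolated)
Conditions: O3, CH2Cl2/MeOH (3:1), −78 °C (stopped at first blue tint); then NaBH4, −78 → 0 °C
Reagents that add atoms: ozone, [O-][O+]=O
Why: Ozonolysis should cleave only the isolated propenyl double bond at −78 °C, and NaBH4 added cold reduces the peroxidic intermediates and the α-aryl aldehyde 14 at once, so that C3 is not epimerised and the C2–O bond is not lost by β-elimination.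

**Step 8**
Reactants: 16 dihydroconiferyl alcohol
Product: 17 4-(3-hydroxypropyl)-2-iodo-6-methoxyphenol
Conditions: I2, NaHCO3, THF/H2O, 0 → 20 °C
Reagents that add atoms: iodine, II
Why: Electrophilic aromatic iodination of the phenoxide should go to the only free position ortho to the oxygen, since the para position carries the side chain.

**Step 9**
Reactants: 17 4-(3-hydroxypropyl)-2-iodo-6-methoxyphenol; 18 ethynyltrimethylsilane
Product: 20 3-[7-methoxy-2-(trimethylsilyl)-1-benzofuran-5-yl]propan-1-ol, via o-alkynylphenol 19 (not isolated)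
Conditions: PdCl2(PPh3)2 (cat.), CuI (cat.), Et3N, DMF, 25 → 80 °C (sealed)
Reagents that add atoms: none
Why: Sonogashira coupling of the iodophenol followed by CuI/base-mediated 5-endo-dig attack of the phenol oxygen on the alkyne (Sonogashira–heteroannulation) should form the benzofuran ring with the silyl group left at C2.

**Step 10**
Reactants: 20 3-[7-methoxy-2-(trimethylsilyl)-1-benzofuran-5-yl]propan-1-ol
Product: 21 3-(2-iodo-7-methoxy-1-benzofuran-5-yl)propan-1-ol
Conditions: ICl (1.05 equiv), CH2Cl2, −78 → −20 °C; aq. Na2S2O3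
Reagents that add atoms: iodine monochloride, ClI
Why: Ipso-iododesilylation, in which the electrophile attacks the silicon-bearing C2 (cation stabilised β to silicon) faster than any C–H position, so the iodide should appear only at C2.

**Step 11**
Reactants: 15 [(2S,3R)-7-methoxy-2-[3-methoxy-4-(methoxymethoxy)phenyl]-2,3-dihydro-1-benzofuran-3-yl]methanol; 21 3-(2-iodo-7-methoxy-1-benzofuran-5-yl)propan-1-ol
Product: 24 3-{2-[(2S,3R)-3-(hydroxymethyl)-7-methoxy-2-[3-methoxy-4-(methoxymethoxy)phenyl]-2,3-dihydro-1-benzofuran-5-yl]-7-methoxy-1-benzofuran-5-yl}propan-1-ol, via O-boryl ether 22 (not isolated), via 5-boryl arene 23 (not isolated)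
Conditions: HBpin (1.1 equiv), THF, 20 °C; then [Ir(OMe)(cod)]2 (cat.), dtbpy (cat.), B2pin2, 65 °C; then 21, PdCl2(dppf) (cat.), aq. K3PO4, 65 °C
Reagents that add atoms: none
Why: Pinacolborane first masks the hydroxyl as its borate, the iridium-catalysed C–H borylation is steric-controlled and should take the only arene C–H without an ortho substituent (C5 of the dihydrobenzofuran), and Suzuki–Miyaura coupling of this boronate with the 2-iodobenzofuran in the same flask forms the biaryl bond while the aqueous base frees the alcohol.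

**Step 12**
Reactants: 24 3-{2-[(2S,3R)-3-(hydroxymethyl)-7-methoxy-2-[3-methoxy-4-(methoxymethoxy)phenyl]-2,3-dihydro-1-benzofuran-5-yl]-7-methoxy-1-benzofuran-5-yl}propan-1-ol
Product: 25 4-[(2S,3R)-3-(hydroxymethyl)-5-[5-(3-hydroxypropyl)-7-methoxy-1-benzofuran-2-yl]-7-methoxy-2,3-dihydro-1-benzofuran-2-yl]-2-methoxyphenol
Conditions: HCl (0.5 M, from AcCl), MeOH/THF, 0 → 40 °C
Reagents that add atoms: none
Why: Acid-catalysed transacetalisation in methanol should remove the methoxymethyl group as dimethoxymethane under conditions mild enough to leave the benzylic C2–O bond, the benzofuran and both stereocentres intact.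

**Compound list**
1 | vanillyl alcohol, 4-(hydroxymethyl)-2-methoxyphenol | COc1cc(CO)ccc1O | starting material
2 | [3-methoxy-4-(methoxymethoxy)phenyl]methanol | COCOc1ccc(CO)cc1OC | intermediate
3 | [3-methoxy-4-(methoxymethoxy)phenyl]methyl methanesulfonate | COCOc1ccc(COS(C)(=O)=O)cc1OC | intermediate (not isolated)
4 | 4-(chloromethyl)-2-methoxy-1-(methoxymethoxy)benzene | COCOc1ccc(CCl)cc1OC | intermediate
5 | 1-bromo-2-fluoro-3-methoxybenzene | COc1cccc(Br)c1F | starting material
6 | (R)-but-3-yn-2-ol | C[C@@H](O)C#C | starting material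
7 | (2R)-4-(2-fluoro-3-methoxyphenyl)but-3-yn-2-ol | C[C@@H](O)C#Cc1cccc(OC)c1F | intermediate
8 | sodium (2R)-4-(2-fluoro-3-methoxyphenyl)but-3-yn-2-olate | C[C@@H]([O-])C#Cc1cccc(OC)c1F.[Na+] | intermediate (not isolated)
9 | 4-({[(2R)-4-(2-fluoro-3-methoxyphenyl)but-3-yn-2-yl]oxy}methyl)-2-methoxy-1-(methoxymethoxy)benzene | C[C@@H](OCc1ccc(OCOC)c(OC)c1)C#Cc1cccc(OC)c1F | intermediate
10 | 4-({[(2R,3Z)-4-(2-fluoro-3-methoxyphenyl)but-3-en-2-yl]oxy}methyl)-2-methoxy-1-(methoxymethoxy)benzene | C[C@@H](OCc1ccc(OCOC)c(OC)c1)/C=C\c1cccc(OC)c1F | intermediate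
11 | 10 lithiated at the benzylic O–CH carbon (configurationally labile carbanion) | C[C@@H](OC([Li])c1ccc(OCOC)c(OC)c1)/C=C\c1cccc(OC)c1F | intermediate (not isolated)
12 | lithium (1S,2S,3E)-2-(2-fluoro-3-methoxyphenyl)-1-[3-methoxy-4-(methoxymethoxy)phenyl]pent-3-en-1-olate | C/C=C/[C@@H](c1cccc(OC)c1F)[C@H]([O-])c1ccc(OCOC)c(OC)c1.[Li+] | intermediate (not isolated)
13 | (2S,3S)-7-methoxy-2-[3-methoxy-4-(methoxymethoxy)phenyl]-3-[(1E)-prop-1-en-1-yl]-2,3-dihydro-1-benzofuran (2,3-trans) | COc1cc([C@H]2Oc3c(OC)cccc3[C@@H]2/C=C/C)ccc1OCOC | intermediate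
14 | (2S,3S)-7-methoxy-2-[3-methoxy-4-(methoxymethoxy)phenyl]-2,3-dihydro-1-benzofuran-3-carbaldehyde | COc1cc([C@H]2Oc3c(OC)cccc3[C@@H]2C=O)ccc1OCOC | intermediate (not isolated)
15 | [(2S,3R)-7-methoxy-2-[3-methoxy-4-(methoxymethoxy)phenyl]-2,3-dihydro-1-benzofuran-3-yl]methanol | COc1cc([C@H]2Oc3c(OC)cccc3[C@@H]2CO)ccc1OCOC | intermediate
16 | dihydroconiferyl alcohol, 4-(3-hydroxypropyl)-2-methoxyphenol | COc1cc(CCCO)ccc1O | starting material
17 | 4-(3-hydroxypropyl)-2-iodo-6-methoxyphenol | COc1cc(CCCO)cc(I)c1O | intermediate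
18 | ethynyltrimethylsilane | C#C[Si](C)(C)C | starting material
19 | 4-(3-hydroxypropyl)-2-methoxy-6-[(trimethylsilyl)ethynyl]phenol | COc1cc(CCCO)cc(C#C[Si](C)(C)C)c1O | intermediate (not isolated)
20 | 3-[7-methoxy-2-(trimethylsilyl)-1-benzofuran-5-yl]propan-1-ol | COc1cc(CCCO)cc2cc([Si](C)(C)C)oc12 | intermediate
21 | 3-(2-iodo-7-methoxy-1-benzofuran-5-yl)propan-1-ol | COc1cc(CCCO)cc2cc(I)oc12 | intermediate
22 | 2-{[(2S,3R)-7-methoxy-2-[3-methoxy-4-(methoxymethoxy)phenyl]-2,3-dihydro-1-benzofuran-3-yl]methoxy}-4,4,5,5-tetramethyl-1,3,2-dioxaborolane | COc1cc([C@H]2Oc3c(OC)cccc3[C@@H]2COB4OC(C)(C)C(C)(C)O4)ccc1OCOC | intermediate (not isolated)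
23 | 22 carrying a second 4,4,5,5-tetramethyl-1,3,2-dioxaborolan-2-yl group at C5 of the dihydrobenzofuran, (2S,3R) | COc1cc([C@H]2Oc3c(OC)cc(B4OC(C)(C)C(C)(C)O4)cc3[C@@H]2COB5OC(C)(C)C(C)(C)O5)ccc1OCOC | intermediate (not isolated)
24 | 3-{2-[(2S,3R)-3-(hydroxymethyl)-7-methoxy-2-[3-methoxy-4-(methoxymethoxy)phenyl]-2,3-dihydro-1-benzofuran-5-yl]-7-methoxy-1-benzofuran-5-yl}propan-1-ol | COc1cc([C@H]2Oc3c(OC)cc(-c4cc5cc(CCCO)cc(OC)c5o4)cc3[C@@H]2CO)ccc1OCOC | intermediate
25 | 4-[(2S,3R)-3-(hydroxymethyl)-5-[5-(3-hydroxypropyl)-7-methoxy-1-benzofuran-2-yl]-7-methoxy-2,3-dihydro-1-benzofuran-2-yl]-2-methoxyphenol | COc1cc([C@H]2Oc3c(OC)cc(-c4cc5cc(CCCO)cc(OC)c5o4)cc3[C@@H]2CO)ccc1O | target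

**Step count and risks**
Total steps: 12. Longest linear sequence: 8 steps (steps 1, 2, 4, 5, 6, 7, 11, 12, from vanillyl alcohol 1).

Steps most likely to fail:

1. Step 6 (proposed new method). The lithium alkoxide may displace fluoride too slowly from the unactivated, methoxy-flanked ring. The heating then needed may let it fragment by retro-allylation or let the benzylic-allylic C3–H epimerise. Fallback in known chemistry, from 10 back to 13: the rearrangement is run alone (n-BuLi, THF, −78 °C, AcOH quench at −78 °C), and the syn homoallylic alcohol (1S,2S,3E)-2-(2-fluoro-3-methoxyphenyl)-1-[3-methoxy-4-(methoxymethoxy)phenyl]pent-3-en-1-ol F1 is isolated and freed from any anti isomer. Its potassium alkoxide (KN(SiMe3)2, 18-crown-6, THF, 0 → 50 °C) then closes the ring in a separate operation by the established intramolecular SNAr etherification of 2-(2-fluoroaryl)ethanols and gives 13.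

2. Step 11. Masking of the free hydroxyl may be incomplete, and the electron-rich aryl boronate may protodeboronate in the aqueous coupling stage, so that little biaryl forms. Fallback, from 15 back to 24: after masking and borylation as before (22, 23), the crude boronate is treated with NaI and TsN(Cl)Na in aqueous THF to give the aryl iodide [(2S,3R)-5-iodo-7-methoxy-2-[3-methoxy-4-(methoxymethoxy)phenyl]-2,3-dihydro-1-benzofuran-3-yl]methanol F2. Sonogashira coupling with 18 (PdCl2(PPh3)2, CuI, Et3N) gives the silyl alkyne [(2S,3R)-7-methoxy-2-[3-methoxy-4-(methoxymethoxy)phenyl]-5-[(trimethylsilyl)ethynyl]-2,3-dihydro-1-benzofuran-3-yl]methanol F3, and K2CO3/MeOH frees the terminal alkyne [(2S,3R)-5-ethynyl-7-methoxy-2-[3-methoxy-4-(methoxymethoxy)phenyl]-2,3-dihydro-1-benzofuran-3-yl]methanol F4. Sonogashira coupling of this alkyne with iodophenol 17 (PdCl2(PPh3)2, CuI, Et3N, DMF, 70 °C) gives the o-alkynylphenol 2-({(2S,3R)-3-(hydroxymethyl)-7-methoxy-2-[3-methoxy-4-(methoxymethoxy)phenyl]-2,3-dihydro-1-benzofuran-5-yl}ethynyl)-4-(3-hydroxypropyl)-6-methoxyphenol F5 (not isolated), whose 5-endo-dig heteroannulation in the same flask builds the benzofuran ring on the core and gives 24.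

3. Step 7. Ozone may also attack the two electron-rich arenes or the acetal, and the transient α-aryl aldehyde may epimerise at C3 or open by β-elimination of the aryloxide before it is reduced. Fallback, from 13 back to 15: dihydroxylation of the propenyl group (OsO4 cat., N-methylmorpholine N-oxide, acetone/H2O) gives the diol 1-[(2S,3R)-7-methoxy-2-[3-methoxy-4-(methoxymethoxy)phenyl]-2,3-dihydro-1-benzofuran-3-yl]propane-1,2-diol F6 (two syn-diol diastereomers). NaIO4 on silica gel in CH2Cl2 at 0 °C cleaves it to aldehyde 14, and the filtrate is run directly into NaBH4/MeOH at −20 °C to give 15.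

**Further compounds**
F1 | step 6 | (1S,2S,3E)-2-(2-fluoro-3-methoxyphenyl)-1-[3-methoxy-4-(methoxymethoxy)phenyl]pent-3-en-1-ol | C/C=C/[C@@H](c1cccc(OC)c1F)[C@H](O)c1ccc(OCOC)c(OC)c1
F2 | step 11 | [(2S,3R)-5-iodo-7-methoxy-2-[3-methoxy-4-(methoxymethoxy)phenyl]-2,3-dihydro-1-benzofuran-3-yl]methanol | COc1cc([C@H]2Oc3c(OC)cc(I)cc3[C@@H]2CO)ccc1OCOC
F3 | step 11 | [(2S,3R)-7-methoxy-2-[3-methoxy-4-(methoxymethoxy)phenyl]-5-[(trimethylsilyl)ethynyl]-2,3-dihydro-1-benzofuran-3-yl]methanol | COc1cc([C@H]2Oc3c(OC)cc(C#C[Si](C)(C)C)cc3[C@@H]2CO)ccc1OCOC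
F4 | step 11 | [(2S,3R)-5-ethynyl-7-methoxy-2-[3-methoxy-4-(methoxymethoxy)phenyl]-2,3-dihydro-1-benzofuran-3-yl]methanol | COc1cc([C@H]2Oc3c(OC)cc(C#C)cc3[C@@H]2CO)ccc1OCOC
F5 | step 11 | 2-({(2S,3R)-3-(hydroxymethyl)-7-methoxy-2-[3-methoxy-4-(methoxymethoxy)phenyl]-2,3-dihydro-1-benzofuran-5-yl}ethynyl)-4-(3-hydroxypropyl)-6-methoxyphenol (not isolated) | COc1cc([C@H]2Oc3c(OC)cc(C#Cc4cc(CCCO)cc(OC)c4O)cc3[C@@H]2CO)ccc1OCOC
F6 | step 7 | 1-[(2S,3R)-7-methoxy-2-[3-methoxy-4-(methoxymethoxy)phenyl]-2,3-dihydro-1-benzofuran-3-yl]propane-1,2-diol (two syn-diol diastereomers) | COc1cc([C@H]2Oc3c(OC)cccc3[C@@H]2C(O)C(C)O)ccc1OCOC
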